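## Retrosynthetic overview

1. Target ⇐ acetylation ⇐ substrate-controlled 1,2-reduction of the bicyclic enedione, which already carries C1, C5, C6 and C7 (locants are the bicyclo[3.2.1]octane numbering of the target: C1 allyl bridgehead, C5 OMe bridgehead, C8 bridging C=O).
2. Enedione ⇐ one oxidative radical (5+2) annulation of 6-allyl-2,3,4-trimethoxyphenol with (E)-isoelemicin: C1–C7 by addition of the alkene to an iron-bound phenoxyl radical, then C5–C6 closure; a chiral iron phosphate sets the absolute configuration.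
3. Phenol ⇐ aromatic Claisen ⇐ 2,3,4-trimethoxyphenol ⇐ Moore benzannulation of a squarate-derived 4-vinylcyclobutenone.
4. (E)-Isoelemicin ⇐ Takai ethylidenation of 3,4,5-trimethoxybenzaldehyde ⇐ p-cresol (bromination/hydrolysis, Cu-methoxylation/methylation).
5. Ring order: cyclobutenone → six-membered carbocycle (benzannulation) → cyclopentanone ring closed across it in the radical step, giving the bicyclo[3.2.1]octane.

The phosphate catalyst is used as the enantiomer that gives the (1S,5R,6R,7S) series in step 9; a first run shows the sense of induction.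

## Route

Step 1
Reactants: 1 squaric acid (3,4-dihydroxycyclobut-3-ene-1,2-dione)
Product: 2 dimethyl squarate (3,4-dimethoxycyclobut-3-ene-1,2-dione)
Conditions: HC(OMe)3 (2.5 equiv), MeOH, reflux, 24 h
Reagents that add atoms: methanol, CO; trimethyl orthoformate, COC(OC)OC
Why: Esterification of the strongly acidic vinylogous diacid with methanol, driven to completion by the orthoformate as water scavenger; no stereocentre is formed.

Step 2
Reactants: 2 dimethyl squarate; 3 vinylmagnesium bromide
Product: 5 (±)-2,3,4-trimethoxy-4-vinylcyclobut-2-en-1-one, via bromomagnesium alkoxide 4 (not isolated)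
Conditions: 3 (1.05 equiv), THF, −78 °C; then MeOTf (1.5 equiv), −78 → 0 °C
Reagents that add atoms: methyl trifluoromethanesulfonate, COS(=O)(=O)C(F)(F)F
Why: 1,2-Addition of the vinyl Grignard reagent to one squarate carbonyl (Moore–Liebeskind cyclobutenone synthesis) and O-methylation of the tertiary alkoxide by the hard electrophile MeOTf in the same flask; the single stereocentre is racemic and is destroyed in step 3.

Step 3
Reactants: 5 (±)-2,3,4-trimethoxy-4-vinylcyclobut-2-en-1-one
Product: 8 2,3,4-trimethoxyphenol, via dienylketene 6 (not isolated), via 2,3,4-trimethoxycyclohexa-2,4-dien-1-one 7 (not isolated)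
Conditions: p-xylene, 138 °C, 2 h, argon
Reagents that add atoms: none
Why: Moore benzannulation: thermal 4π-electrocyclic ring opening (methoxy rotates outward, vinyl inward) to 6, 6π-electrocyclisation to 7 and tautomerisation to the phenol, which places OH, OMe, OMe, OMe on four contiguous carbons; no stereocentre remains.

Step 4
Reactants: 8 2,3,4-trimethoxyphenol; 9 allyl bromide
Product: 10 1-(allyloxy)-2,3,4-trimethoxybenzene
Conditions: K2CO3, acetone, reflux
Reagents that add atoms: none
Why: Williamson O-allylation of the phenoxide (SN2 on allyl bromide); no stereocentre.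

Step 5
Reactants: 10 1-(allyloxy)-2,3,4-trimethoxybenzene
Product: 12 6-allyl-2,3,4-trimethoxyphenol, via 6-allyl-2,3,4-trimethoxycyclohexa-2,4-dien-1-one 11 (not isolated)
Conditions: N,N-diethylaniline, 190 °C, 6 h
Reagents that add atoms: none
Why: Aromatic Claisen rearrangement ([3,3]) to the only free ortho position (the other bears OMe), then tautomerisation of dienone 11; no stereocentre remains.

Step 6
Reactants: 13 p-cresol
Product: 16 3,5-dibromo-4-hydroxybenzaldehyde, via 2,6-dibromo-4-methylphenol 14 (not isolated), via 2,6-dibromo-4-(dibromomethyl)phenol 15 (not isolated)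
Conditions: Br2 (2 equiv), o-dichlorobenzene, 30 °C; Br2 (2 equiv), 150 °C; then H2O, 100 °C
Reagents that add atoms: bromine, BrBr; water, O
Why: Electrophilic aromatic bromination at both positions ortho to OH, then high-temperature side-chain (benzylic) dibromination and hydrolysis of the benzal bromide, the established technical route from p-cresol; no stereocentre.

Step 7
Reactants: 16 3,5-dibromo-4-hydroxybenzaldehyde
Product: 18 3,4,5-trimethoxybenzaldehyde, via sodium 4-formyl-2,6-dimethoxyphenolate 17 (not isolated)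
Conditions: NaOMe (4 equiv), CuCl (10 mol %), DMF–MeOH, 115 °C; then Me2SO4 (2.5 equiv), 60 °C
Reagents that add atoms: sodium methoxide, C[O-].[Na+]; dimethyl sulfate, COS(=O)(=O)OC
Why: Copper(I)-catalysed Ullmann-type methoxylation of both aryl bromides (the substrate reacts as its phenoxide) and Williamson O-methylation of phenoxide 17 with dimethyl sulfate in the same pot; no stereocentre.

Step 8
Reactants: 18 3,4,5-trimethoxybenzaldehyde; 19 1,1-diiodoethane
Product: 20 (E)-1,2,3-trimethoxy-5-(prop-1-en-1-yl)benzene ((E)-isoelemicin)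
Conditions: CrCl2 (6 equiv), THF, 25 °C
Reagents that add atoms: none
Why: Takai–Utimoto alkylidenation: the gem-dichromium ethylidene species formed from 19 and CrCl2 adds to the aldehyde and eliminates to the (E)-alkene (E:Z about 9:1 or better), so the alkene geometry is set here; no stereocentre.

Step 9
Reactants: 12 6-allyl-2,3,4-trimethoxyphenol; 20 (E)-isoelemicin
Product: 23 (1S,5R,6R,7S)-1-allyl-3,5-dimethoxy-7-methyl-6-(3,4,5-trimethoxyphenyl)bicyclo[3.2.1]oct-2-ene-4,8-dione, via benzylic radical 21 (not isolated), via bicyclic methoxycarbenium ion 22 (not isolated)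
Conditions: 20 (2 equiv), Fe[TRIP]3 (5 mol %, whichever enantiomer leads to the (1S,5R,6R,7S) series; TRIP = 3,3′-bis(2,4,6-triisopropylphenyl)-BINOL phosphate), t-BuOOt-Bu (1.2 equiv), ClCH2CH2Cl–HFIP 1:1, 0 °C → rt; then H2O/NaHCO3
Reagents that add atoms: water, O
Why: Proposed new method: oxidative radical (5+2) annulation in which the chiral iron(III) phosphate binds 12 as a chelated phenoxide (O8 and the 5-OMe), the peroxide oxidises it to an iron-bound phenoxyl radical, and the CHMe carbon of 20 adds to the allyl-bearing ortho carbon on the face left open by the phosphate (radical C1–C7 bond formation, sets C1 and C7, gives 21), after which oxidation of the benzylic radical and closure onto the nucleophilic C5 enol-ether carbon with aryl endo and trans to the exo methyl (sets C6 and C5) gives 22, hydrolysed to the enedione on work-up; the closest known reaction types are the iron-catalysed oxidative radical cross-coupling/cyclisation of phenols with styrenes, chiral iron phosphate oxidative phenol coupling, and the cationic or anodic (5+2) reaction of 2-allyl-methoxyphenols with (E)-propenylarenes.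

Step 10
Reactants: 23 (1S,5R,6R,7S)-1-allyl-3,5-dimethoxy-7-methyl-6-(3,4,5-trimethoxyphenyl)bicyclo[3.2.1]oct-2-ene-4,8-dione
Product: 24 (1S,4R,5S,6R,7S)-1-allyl-4-hydroxy-3,5-dimethoxy-7-methyl-6-(3,4,5-trimethoxyphenyl)bicyclo[3.2.1]oct-2-en-8-one
Conditions: NaBH4 (1.0 equiv), CeCl3·7H2O (1.1 equiv), MeOH, −40 °C
Reagents that add atoms: none
Why: Luche 1,2-reduction of the conjugated C4 ketone (the C8 ketone between two quaternary bridgeheads reacts more slowly), with hydride delivered to the open face of C4 syn to the one-carbon C8 bridge and anti to the C6–C7 bridge carrying the endo aryl group, which sets 4R (OH pseudo-equatorial, syn to the two-carbon bridge).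

Step 11
Reactants: 24 (1S,4R,5S,6R,7S)-1-allyl-4-hydroxy-3,5-dimethoxy-7-methyl-6-(3,4,5-trimethoxyphenyl)bicyclo[3.2.1]oct-2-en-8-one
Product: 25 (1S,4R,5S,6R,7S)-3,5-dimethoxy-7-methyl-8-oxo-1-(prop-2-en-1-yl)-6-(3,4,5-trimethoxyphenyl)bicyclo[3.2.1]oct-2-en-4-yl acetate
Conditions: Ac2O (2 equiv), Et3N, DMAP (10 mol %), CH2Cl2, 0 → 25 °C
Reagents that add atoms: acetic anhydride, CC(=O)OC(C)=O
Why: DMAP-catalysed acyl transfer to the hindered secondary alcohol with retention at C4 and no change elsewhere, giving the target.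

## Compound list

1 | squaric acid | OC1=C(O)C(=O)C1=O | starting material
2 | dimethyl squarate | COC1=C(OC)C(=O)C1=O | intermediate
3 | vinylmagnesium bromide | C=C[Mg]Br | starting material
4 | bromomagnesium 2,3-dimethoxy-4-oxo-1-vinylcyclobut-2-en-1-olate (racemic, not isolated) | C=CC1([O-])C(OC)=C(OC)C1=O.[Mg+2].[Br-] | intermediate
5 | (±)-2,3,4-trimethoxy-4-vinylcyclobut-2-en-1-one | C=CC1(OC)C(OC)=C(OC)C1=O | intermediate
6 | (3Z)-2,3,4-trimethoxyhexa-1,3,5-trien-1-one (dienylketene, not isolated) | O=C=C(OC)/C(OC)=C(OC)\C=C | intermediate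
7 | 2,3,4-trimethoxycyclohexa-2,4-dien-1-one (not isolated) | O=C1CC=C(OC)C(OC)=C1OC | intermediate
8 | 2,3,4-trimethoxyphenol | COc1ccc(O)c(OC)c1OC | intermediate
9 | allyl bromide | C=CCBr | starting material
10 | 1-(allyloxy)-2,3,4-trimethoxybenzene | C=CCOc1ccc(OC)c(OC)c1OC | intermediate
11 | 6-allyl-2,3,4-trimethoxycyclohexa-2,4-dien-1-one (racemic, not isolated) | C=CCC1C=C(OC)C(OC)=C(OC)C1=O | intermediate
12 | 6-allyl-2,3,4-trimethoxyphenol | C=CCc1cc(OC)c(OC)c(OC)c1O | intermediate
13 | p-cresol | Cc1ccc(O)cc1 | starting material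
14 | 2,6-dibromo-4-methylphenol (not isolated) | Cc1cc(Br)c(O)c(Br)c1 | intermediate
15 | 2,6-dibromo-4-(dibromomethyl)phenol (not isolated) | BrC(Br)c1cc(Br)c(O)c(Br)c1 | intermediate
16 | 3,5-dibromo-4-hydroxybenzaldehyde | O=Cc1cc(Br)c(O)c(Br)c1 | intermediate
17 | sodium 4-formyl-2,6-dimethoxyphenolate (not isolated) | [Na+].[O-]c1c(OC)cc(C=O)cc1OC | intermediate
18 | 3,4,5-trimethoxybenzaldehyde | COc1cc(C=O)cc(OC)c1OC | intermediate
19 | 1,1-diiodoethane | CC(I)I | starting material
20 | (E)-1,2,3-trimethoxy-5-(prop-1-en-1-yl)benzene ((E)-isoelemicin) | C/C=C/c1cc(OC)c(OC)c(OC)c1 | intermediate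
21 | (2S)-2-[(1S)-1-allyl-3,4,5-trimethoxy-2-oxocyclohexa-3,5-dien-1-yl]-1-(3,4,5-trimethoxyphenyl)propyl radical (benzylic radical, not isolated) | C=CC[C@]1([C@@H](C)[CH]c2cc(OC)c(OC)c(OC)c2)C=C(OC)C(OC)=C(OC)C1=O | intermediate
22 | (1S,5R,6R,7S)-1-allyl-3,4,5-trimethoxy-7-methyl-8-oxo-6-(3,4,5-trimethoxyphenyl)bicyclo[3.2.1]oct-2-en-4-ylium (C4 methoxycarbenium ion, not isolated) | C=CC[C@]12C=C(OC)C(=[O+]C)[C@](OC)(C1=O)[C@@H](c1cc(OC)c(OC)c(OC)c1)[C@@H]2C | intermediate
23 | (1S,5R,6R,7S)-1-allyl-3,5-dimethoxy-7-methyl-6-(3,4,5-trimethoxyphenyl)bicyclo[3.2.1]oct-2-ene-4,8-dione (target numbering; aryl endo, methyl exo) | C=CC[C@]12C=C(OC)C(=O)[C@](OC)(C1=O)[C@@H](c1cc(OC)c(OC)c(OC)c1)[C@@H]2C | intermediate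
24 | (1S,4R,5S,6R,7S)-1-allyl-4-hydroxy-3,5-dimethoxy-7-methyl-6-(3,4,5-trimethoxyphenyl)bicyclo[3.2.1]oct-2-en-8-one | C=CC[C@]12C=C(OC)[C@@H](O)[C@](OC)(C1=O)[C@@H](c1cc(OC)c(OC)c(OC)c1)[C@@H]2C | intermediate
25 | (1S,4R,5S,6R,7S)-3,5-dimethoxy-7-methyl-8-oxo-1-(prop-2-en-1-yl)-6-(3,4,5-trimethoxyphenyl)bicyclo[3.2.1]oct-2-en-4-yl acetate (CNP0181407.1) | C=CC[C@]12C=C(OC)[C@@H](OC(C)=O)[C@](OC)(C1=O)[C@@H](c1cc(OC)c(OC)c(OC)c1)[C@@H]2C | target

## Step count and risks

Total: 11 steps. Longest linear sequence: 8 steps (steps 1–5, then 9–11); the arene branch (steps 6–8) joins at step 9.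

The three steps most likely to fail:

Step 9 is the main risk. The oxidised intermediate may close on the dienone oxygen (hydrobenzofuranone) instead of C5, the alkene may add at the methoxy-bearing ortho carbon, and the chiral iron phosphate may give low ee. The fallback is a polar Lewis-acid route. It sets out from 12: oxidative demethylation with (NH4)2Ce(NO3)6 in MeCN–H2O at 0 °C gives 2-allyl-5,6-dimethoxy-1,4-benzoquinone F1. F1 and 20 are then combined in CH2Cl2 at −78 °C with a stoichiometric Ti(IV)–TADDOLate (TiCl4/Ti(OiPr)4/TADDOL, antipode chosen for this series), which promotes an enantioselective cationic (5+2) cycloaddition to (1S,5R,6R,7S)-1-allyl-3-hydroxy-5-methoxy-7-methyl-6-(3,4,5-trimethoxyphenyl)bicyclo[3.2.1]oct-2-ene-4,8-dione F2. O-Methylation of the enol (MeI, K2CO3, acetone) brings the route back at 23.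

Step 10 may reduce the C8 ketone as well, or deliver hydride from the wrong face. The fallback sets out from 23. If the reduction gives mainly the C4 epimer, (1S,4S,5S,6R,7S)-1-allyl-4-hydroxy-3,5-dimethoxy-7-methyl-6-(3,4,5-trimethoxyphenyl)bicyclo[3.2.1]oct-2-en-8-one F3, this alcohol is not oxidised back. Instead it is inverted and acetylated in one operation by a Mitsunobu reaction (AcOH, PPh3, DIAD, THF, 0 °C), which comes back to the route at 25 and replaces step 11.

Step 2 may fail through incomplete O-methylation of the hindered magnesium alkoxide or ring opening on warming. The fallback sets out from 2: the Grignard addition (via 4) is quenched with aqueous NH4Cl to give (±)-4-hydroxy-2,3-dimethoxy-4-vinylcyclobut-2-en-1-one F4. Thermolysis (p-xylene, 138 °C, argon) gives the C2-symmetric 2,3-dimethoxybenzene-1,4-diol F5. Mono-allylation (allyl bromide 1.0 equiv, K2CO3, acetone, unreacted F5 recycled) gives 4-(allyloxy)-2,3-dimethoxyphenol F6, and methylation of the remaining OH (MeI, K2CO3) comes back to the route at 10.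

## Further compounds

F1 | step 9 | 2-allyl-5,6-dimethoxy-1,4-benzoquinone | C=CCC1=CC(=O)C(OC)=C(OC)C1=O
F2 | step 9 | (1S,5R,6R,7S)-1-allyl-3-hydroxy-5-methoxy-7-methyl-6-(3,4,5-trimethoxyphenyl)bicyclo[3.2.1]oct-2-ene-4,8-dione | C=CC[C@]12C=C(O)C(=O)[C@](OC)(C1=O)[C@@H](c1cc(OC)c(OC)c(OC)c1)[C@@H]2C
F3 | step 10 | (1S,4S,5S,6R,7S)-1-allyl-4-hydroxy-3,5-dimethoxy-7-methyl-6-(3,4,5-trimethoxyphenyl)bicyclo[3.2.1]oct-2-en-8-one | C=CC[C@]12C=C(OC)[C@H](O)[C@](OC)(C1=O)[C@@H](c1cc(OC)c(OC)c(OC)c1)[C@@H]2C
F4 | step 2 | (±)-4-hydroxy-2,3-dimethoxy-4-vinylcyclobut-2-en-1-one | C=CC1(O)C(OC)=C(OC)C1=O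
F5 | step 2 | 2,3-dimethoxybenzene-1,4-diol | COc1c(O)ccc(O)c1OC
F6 | step 2 | 4-(allyloxy)-2,3-dimethoxyphenol | C=CCOc1ccc(O)c(OC)c1OC
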